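1. An easy step first: a Z molecule at G stands at a fork, towards Q or towards X. The proposed steps Z + G + Q → G + D and Z + G + X → G + E both carry Z and G, so Z, G and time cancel from the odds, which rest on Q/X and the ratio of the two constants.

| flask | Q | X | Z | L | remark | time |
|---|---|---|---|---|---|---|
| south | 0.10 M | 0.10 M | 0.15 M | 15 mM | run made earlier |  |
| north-west | 0.10 M | 0.10 M | 0.60 M | 15 mM | run made earlier |  |
| flask | 0.10 M | 0.10 M | 0.300 M | 15 mM |  | 30 h |

| run | time / h | Q / % | X / % |
|---|---|---|---|
| south | 5.00 | 39.7 | 46.9 |
| south | 10.0 | 27.3 | 40.9 |
| south | 15.0 | 18.7 | 38.4 |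
| south | 20.0 | 15.2 | 36.4 |
| south | 25.0 | 12.8 | 32.5 |
| north-west | 5.00 | 18.6 | 35.9 |
| north-west | 10.0 | 3.5 | 20.2 |
| north-west | 15.0 | 0.1 | 10.7 |
| north-west | 20.0 | 0.2 | 5.1 |
| north-west | 25.0 | 0 | 0.8 |

(standard deviation of a reading: 1 percentage point)

- G is single-handed; Q and X are mirror images of each other, charged as a racemate, each of them at the stated concentration
- the numbers in the tables scatter by 1 percentage point (one standard deviation)
- steps that have been proposed: Z <-> J; D <-> E; L -> G; Z + G + X -> G + E; Z + G + Q -> G + D
- an excess is the difference of the two amounts in percent of their sum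
- an excess is below zero if the other one leads

1. part of the Q and X charged together that has reacted at 30 h
2. excess of D over E in the product at 30 h
3. excess of X over Q among what is left of the two at 30 h

2. That ratio is the selectivity factor s, the logarithm of the fall of Q over the logarithm of the fall of X, each measured against its own charge. The north-west run at 5.00 h reads s = 2.98. The south run at 10.0 h, with a quarter of the Z, reads 3.01.

3. With Q and X equal, a molecule takes the Q branch with chance 74.9 %, so the first product has an excess of 49.8 %.

4. The flask has half the Z of the north-west run for twice the time. This reckoning therefore assumes that the flask ends like that run at 15.0 h, with 21.4 % of the charge of X left. Raising this to the power s leaves 1.00 % of the charge of Q.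

5. Turned round: for the product to keep its first excess, with D/E equal to s, down to that Q, X would have to stand at 66.8 % of its charge, more than the 21.4 % reckoned from s. So X is consumed too. This reckoning gives c 88.8 %, eP 11.5 % and eS 91.0 %.

6. The forecast gives c 84.3 %, eP 15.9 % and eS 85 %, from "Q is consumed about three times faster than X in both runs".

7. The flask gives c 89.1 %, eP 6.99 % and eS 92.4 %.

    Z ⇌ J (K = 0.790, k = 0.00100 min⁻¹)
    D ⇌ E (k = 8.70 × 10⁻⁵ min⁻¹)
    L → G (k = 6.70 × 10⁻⁴ min⁻¹)
    Z + G + X → G + E (k = 1.60 L² mol⁻² min⁻¹)
    Z + G + Q → G + D (k = 4.90 L² mol⁻² min⁻¹)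

The eP of the flask stands 4.5 percentage points below this reckoning. From what the flask leaves of its charge, Q 0.83 % and X 21 %, s comes out at 3.07. The neighbour flask with 0.075 M of Z reaches c 32.4 %, leaves Q 54 % and X 82 %, and gives s = 3.06. The low eP of the flask is mainly due to the branch Z + G + X → G + E: the same flask without that branch ends at eP 79.0 % instead of 6.99 %.

All runs come from a simulation on assumed constants, and the scatter is random.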